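The C2–C3 bond of the dihydrofuran ring is the disconnection on which the route rests. That ring hides a homoallylic alcohol: the benzylic carbinol carbon C3 is bonded to C2, which carries ring oxygen O1 and the exocyclic C(=CH2) unit, the pattern left by a [2,3]-Wittig shift. Run across an eight-membered 4H,6H-1,5-benzodioxocine, the shift should in one operation contract the ring to the 2,3-dihydrobenzofuran, form C2–C3, set both stereocentres (2,3-cis) and unveil the methylene group. The precursor is that benzodioxocine: a cis in-ring aryl enol ether bearing a silyloxymethyl group on its alkene carbon C3, a benzylic OCH2, the acetyl group as a dioxolane and the phenol as a TIPS ether.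

Key step: step 9

Assumption: the (S,S)-bis(oxazoline) is taken to give the (2R,3R) series; the sense of induction on this cyclic substrate has to be checked on the first run, and the (R,R)-ligand replaces it if the sense is opposite.

Step 1
Reactants: 1 2-methylidenepropane-1,3-diol
Product: 2 2-{[(tert-butyldimethylsilyl)oxy]methyl}prop-2-en-1-ol
Conditions: NaH (1.0 equiv), THF, 0 °C to rt; TBSCl (1.0 equiv)
Reagents that add atoms: tert-butyl(chloro)dimethylsilane, CC(C)(C)[Si](C)(C)Cl
Why: O-silylation of the sparingly soluble monosodium alkoxide of a symmetrical diol should stop after one silyl group.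

Step 2
Reactants: 2 2-{[(tert-butyldimethylsilyl)oxy]methyl}prop-2-en-1-ol
Product: 3 {[2-(bromomethyl)prop-2-en-1-yl]oxy}(tert-butyl)dimethylsilane
Conditions: CBr4, PPh3, CH2Cl2, 0 °C
Reagents that add atoms: carbon tetrabromide, BrC(Br)(Br)Br
Why: The Appel reaction converts the primary allylic alcohol into the bromide under neutral conditions that leave the silyl ether intact.

Step 3
Reactants: 4 5-bromo-2,4-dihydroxybenzaldehyde
Product: 5 5-bromo-2-hydroxy-4-[(triisopropylsilyl)oxy]benzaldehyde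
Conditions: TIPSCl (1.05 equiv), imidazole, CH2Cl2, 0 °C
Reagents that add atoms: chlorotri(propan-2-yl)silane, CC(C)[Si](Cl)(C(C)C)C(C)C
Why: Silylation should pick the 4-hydroxyl, because the 2-hydroxyl is held in a hydrogen bond to the aldehyde and is the less acidic and less accessible of the two.

Step 4
Reactants: 5 5-bromo-2-hydroxy-4-[(triisopropylsilyl)oxy]benzaldehyde; 6 tributyl(1-ethoxyvinyl)stannane
Product: 8 2-hydroxy-5-(2-methyl-1,3-dioxolan-2-yl)-4-[(triisopropylsilyl)oxy]benzaldehyde, via 1-ethoxyvinyl arene 7 (not isolated)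
Conditions: Pd(PPh3)2Cl2 (5 mol%), toluene, 100 °C; then ethane-1,2-diol (10 equiv), PPTS (10 mol%), rt; Et3N
Reagents that add atoms: ethane-1,2-diol, OCCO
Why: Stille coupling brings in the masked acetyl group, and acid-catalysed ketal exchange of the α-aryl enol ether with the diol (the way 2-methoxypropene makes acetonides) gives the dioxolane before any other acid-sensitive group exists, the chelated and doubly donor-substituted aldehyde being too unreactive to acetalise without water removal.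

Step 5
Reactants: 8 2-hydroxy-5-(2-methyl-1,3-dioxolan-2-yl)-4-[(triisopropylsilyl)oxy]benzaldehyde
Product: 9 2-(ethenyloxy)-5-(2-methyl-1,3-dioxolan-2-yl)-4-[(triisopropylsilyl)oxy]benzaldehyde
Conditions: Cu(OAc)2 (1 equiv), 2,4,6-trivinylcyclotriboroxane–pyridine complex (0.7 equiv), pyridine, CH2Cl2, air, rt
Reagents that add atoms: 2,4,6-trivinylcyclotriboroxane–pyridine complex, C=CB1OB(C=C)OB(C=C)O1.c1ccncc1
Why: Copper-mediated oxidative O-vinylation of a phenol with a vinylboron reagent (Chan–Lam-type coupling) runs at room temperature in pyridine and should spare the aldehyde, the ketal and the silyl ether.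

Step 6
Reactants: 9 2-(ethenyloxy)-5-(2-methyl-1,3-dioxolan-2-yl)-4-[(triisopropylsilyl)oxy]benzaldehyde
Product: 10 [2-(ethenyloxy)-5-(2-methyl-1,3-dioxolan-2-yl)-4-[(triisopropylsilyl)oxy]phenyl]methanol
Conditions: NaBH4, MeOH/THF, 0 °C
Reagents that add atoms: none
Why: Borohydride reduction of the aryl aldehyde is chemoselective and leaves the vinyl ether, the ketal and the silyl ether untouched.

Step 7
Reactants: 10 [2-(ethenyloxy)-5-(2-methyl-1,3-dioxolan-2-yl)-4-[(triisopropylsilyl)oxy]phenyl]methanol; 3 {[2-(bromomethyl)prop-2-en-1-yl]oxy}(tert-butyl)dimethylsilane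
Product: 11 tert-butyl{[2-({[2-(ethenyloxy)-5-(2-methyl-1,3-dioxolan-2-yl)-4-[(triisopropylsilyl)oxy]phenyl]methoxy}methyl)prop-2-en-1-yl]oxy}dimethylsilane
Conditions: NaH, Bu4NI (cat.), THF/DMF, 0 °C to rt
Reagents that add atoms: none
Why: Williamson etherification of the primary benzylic alkoxide with a reactive allylic bromide should be fast, and every other group present is base-stable.

Step 8
Reactants: 11 tert-butyl{[2-({[2-(ethenyloxy)-5-(2-methyl-1,3-dioxolan-2-yl)-4-[(triisopropylsilyl)oxy]phenyl]methoxy}methyl)prop-2-en-1-yl]oxy}dimethylsilane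
Product: 12 3-{[(tert-butyldimethylsilyl)oxy]methyl}-8-(2-methyl-1,3-dioxolan-2-yl)-9-[(triisopropylsilyl)oxy]-4H,6H-1,5-benzodioxocine (C2=C3 cis in the ring)
Conditions: (H2IMes)(PCy3)Cl2Ru=CHPh, second-generation Grubbs catalyst (10 mol%), toluene (5 mM), 80 °C
Reagents that add atoms: none
Why: Ring-closing metathesis of the aryl vinyl ether onto the 1,1-disubstituted alkene should give the cyclic trisubstituted enol ether with loss of ethene, the ortho-fused benzene ring pre-organising the eight-membered closure and the ring size allowing only the cis double bond.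

Step 9
Reactants: 12 3-{[(tert-butyldimethylsilyl)oxy]methyl}-8-(2-methyl-1,3-dioxolan-2-yl)-9-[(triisopropylsilyl)oxy]-4H,6H-1,5-benzodioxocine
Product: 14 (2R,3R)-2-[3-(tert-butyldimethylsilyloxy)prop-1-en-2-yl]-5-(2-methyl-1,3-dioxolan-2-yl)-6-(triisopropylsilyloxy)-2,3-dihydro-1-benzofuran-3-ol, via C6-lithiated benzodioxocine 13 (not isolated)
Conditions: t-BuLi (2 equiv), 2,2'-(propane-2,2-diyl)bis[(4S)-4-isopropyl-4,5-dihydro-1,3-oxazole] (2.2 equiv), hexane, −78 °C to −40 °C; aq. NH4Cl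
Reagents that add atoms: none
Why: Proposed new method: the ligand-bound t-BuLi should take one of the two enantiotopic benzylic hydrogens at C6 (numbering of 12), and the α-oxy carbanion 13 should add to the enol-ether carbon C2 on the far side of the ring while the allylic C4–O5 bond breaks and the C3=C4 methylene appears, a suprafacial six-electron [2,3]-Wittig shift over C6–O5–C4–C3=C2. The closest known reactions are [2,3]-Wittig ring contractions of medium and large cyclic allylic ethers and the enantioselective [2,3]-Wittig rearrangement of acyclic allyl benzyl ethers under alkyllithium–bis(oxazoline) control, whereas an eight-to-five transannular contraction onto an aryl enol ether has not been shown. The dihydrofuran ring (O1, C2, C3, C3a, C7a of 14) closes by transannular 1,5 C–C bond formation, formally a 5-exo-trig attack of C6 on the C2=C3 bond. C3 of 14 is controlled by the ligand, which selects the hydrogen (the pro-R one if lithiation is retentive and the shift invertive, as is usual for α-oxy organolithiums) and must keep 13 from epimerising before it rearranges, while C2 follows from C3 because the forming bond belongs to both the sigmatropic array and the new ring, a bicyclo[3.3.0]-like transition state that can only be cis-fused and so puts hydroxyl and alkenyl group cis. The step needs benzylic lithiation to beat deprotonation at the allylic OCH2 (C4), the aryl C10–H and the vinylic C2–H, and the [2,3] shift to beat the [1,2] shift: the benzylic site is the most acidic and lies next to the coordinating O5, the bulky TIPS ether is a poor directing group, the ring holds the enol ether cis and within reach of C6, low temperature favours the concerted path, and acetyl and phenol travel as dioxolane and silyl ether, both inert to the base.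

Step 10
Reactants: 14 (2R,3R)-2-[3-(tert-butyldimethylsilyloxy)prop-1-en-2-yl]-5-(2-methyl-1,3-dioxolan-2-yl)-6-(triisopropylsilyloxy)-2,3-dihydro-1-benzofuran-3-ol; 15 angelic acid [(2Z)-2-methylbut-2-enoic acid]
Product: 17 (2R,3R)-2-[3-(tert-butyldimethylsilyloxy)prop-1-en-2-yl]-5-(2-methyl-1,3-dioxolan-2-yl)-6-(triisopropylsilyloxy)-2,3-dihydro-1-benzofuran-3-yl (2Z)-2-methylbut-2-enoate, via angelic 2,4,6-trichlorobenzoic anhydride 16 (not isolated)
Conditions: 15 (3 equiv), 2,4,6-trichlorobenzoyl chloride, Et3N, toluene, rt; then 14, 75 °C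
Reagents that add atoms: none
Why: Yamaguchi-type esterification through the mixed anhydride, run without DMAP, acylates hindered secondary alcohols at the unshielded angeloyl carbonyl while keeping the Z geometry, and it breaks no bond at C2 or C3.

Step 11
Reactants: 17 (2R,3R)-2-[3-(tert-butyldimethylsilyloxy)prop-1-en-2-yl]-5-(2-methyl-1,3-dioxolan-2-yl)-6-(triisopropylsilyloxy)-2,3-dihydro-1-benzofuran-3-yl (2Z)-2-methylbut-2-enoate
Product: 18 (2R,3R)-5-acetyl-2-[3-(tert-butyldimethylsilyloxy)prop-1-en-2-yl]-6-(triisopropylsilyloxy)-2,3-dihydro-1-benzofuran-3-yl (2Z)-2-methylbut-2-enoate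
Conditions: PPTS (20 mol%), acetone/H2O (10:1), rt
Reagents that add atoms: water, O
Why: Acid-catalysed hydrolysis of a ketal on an electron-rich arene is fast under PPTS, well below the acidity that ionises the benzylic ester or cleaves the silyl ethers, and the freed acetyl group then deactivates the ring toward loss of the C3 ester.

Step 12
Reactants: 18 (2R,3R)-5-acetyl-2-[3-(tert-butyldimethylsilyloxy)prop-1-en-2-yl]-6-(triisopropylsilyloxy)-2,3-dihydro-1-benzofuran-3-yl (2Z)-2-methylbut-2-enoate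
Product: 19 (2R,3R)-5-acetyl-6-hydroxy-2-(3-hydroxyprop-1-en-2-yl)-2,3-dihydro-1-benzofuran-3-yl (2Z)-2-methylbut-2-enoate
Conditions: Bu4NF, AcOH (1:1, 3 equiv each), THF, 0 °C to rt
Reagents that add atoms: none
Why: Fluoride desilylation buffered with acetic acid removes the aryl TIPS and primary TBS ethers while keeping the phenol protonated, which should suppress acyl migration and phenoxide-assisted loss of the benzylic ester.

Step 13
Reactants: 19 (2R,3R)-5-acetyl-6-hydroxy-2-(3-hydroxyprop-1-en-2-yl)-2,3-dihydro-1-benzofuran-3-yl (2Z)-2-methylbut-2-enoate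
Product: 20 (2R,3R)-2-[3-(acetyloxy)prop-1-en-2-yl]-5-acetyl-6-hydroxy-2,3-dihydro-1-benzofuran-3-yl (2Z)-2-methylbut-2-enoate (CNP0323250.1)
Conditions: Ac2O (1.2 equiv), pyridine, CH2Cl2, 0 °C
Reagents that add atoms: acetic anhydride, CC(=O)OC(C)=O
Why: Acetylation should take the primary allylic alcohol only, since the phenol is hydrogen-bonded to the ortho acetyl group and is acylated only under forcing conditions.

Compound list
1 | 2-methylidenepropane-1,3-diol | C=C(CO)CO | starting material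
2 | 2-{[(tert-butyldimethylsilyl)oxy]methyl}prop-2-en-1-ol | C=C(CO)CO[Si](C)(C)C(C)(C)C | intermediate
3 | {[2-(bromomethyl)prop-2-en-1-yl]oxy}(tert-butyl)dimethylsilane | C=C(CBr)CO[Si](C)(C)C(C)(C)C | intermediate
4 | 5-bromo-2,4-dihydroxybenzaldehyde | O=Cc1cc(Br)c(O)cc1O | starting material
5 | 5-bromo-2-hydroxy-4-[(triisopropylsilyl)oxy]benzaldehyde | O=Cc1cc(Br)c(O[Si](C(C)C)(C(C)C)C(C)C)cc1O | intermediate
6 | tributyl(1-ethoxyvinyl)stannane | CCCC[Sn](CCCC)(CCCC)C(=C)OCC | starting material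
7 | 5-(1-ethoxyethenyl)-2-hydroxy-4-[(triisopropylsilyl)oxy]benzaldehyde (not isolated) | O=Cc1cc(C(=C)OCC)c(O[Si](C(C)C)(C(C)C)C(C)C)cc1O | intermediate
8 | 2-hydroxy-5-(2-methyl-1,3-dioxolan-2-yl)-4-[(triisopropylsilyl)oxy]benzaldehyde | O=Cc1cc(C2(C)OCCO2)c(O[Si](C(C)C)(C(C)C)C(C)C)cc1O | intermediate
9 | 2-(ethenyloxy)-5-(2-methyl-1,3-dioxolan-2-yl)-4-[(triisopropylsilyl)oxy]benzaldehyde | O=Cc1cc(C2(C)OCCO2)c(O[Si](C(C)C)(C(C)C)C(C)C)cc1OC=C | intermediate
10 | [2-(ethenyloxy)-5-(2-methyl-1,3-dioxolan-2-yl)-4-[(triisopropylsilyl)oxy]phenyl]methanol | OCc1cc(C2(C)OCCO2)c(O[Si](C(C)C)(C(C)C)C(C)C)cc1OC=C | intermediate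
11 | tert-butyl{[2-({[2-(ethenyloxy)-5-(2-methyl-1,3-dioxolan-2-yl)-4-[(triisopropylsilyl)oxy]phenyl]methoxy}methyl)prop-2-en-1-yl]oxy}dimethylsilane | C=COc1cc(O[Si](C(C)C)(C(C)C)C(C)C)c(C2(C)OCCO2)cc1COCC(=C)CO[Si](C)(C)C(C)(C)C | intermediate
12 | 3-{[(tert-butyldimethylsilyl)oxy]methyl}-8-(2-methyl-1,3-dioxolan-2-yl)-9-[(triisopropylsilyl)oxy]-4H,6H-1,5-benzodioxocine, C2=C3 cis in the ring | CC(C)(C)[Si](C)(C)OC/C1=C/Oc2cc(O[Si](C(C)C)(C(C)C)C(C)C)c(C3(C)OCCO3)cc2COC1 | intermediate
13 | (6R)-6-lithio derivative of 12, ligand-bound (not isolated; configuration as expected for removal of the pro-R hydrogen) | CC(C)(C)[Si](C)(C)OC/C1=C/Oc2cc(O[Si](C(C)C)(C(C)C)C(C)C)c(C3(C)OCCO3)cc2[C@@H]([Li])OC1 | intermediate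
14 | (2R,3R)-2-[3-(tert-butyldimethylsilyloxy)prop-1-en-2-yl]-5-(2-methyl-1,3-dioxolan-2-yl)-6-(triisopropylsilyloxy)-2,3-dihydro-1-benzofuran-3-ol | C=C(CO[Si](C)(C)C(C)(C)C)[C@H]1Oc2cc(O[Si](C(C)C)(C(C)C)C(C)C)c(C3(C)OCCO3)cc2[C@H]1O | intermediate
15 | angelic acid, (2Z)-2-methylbut-2-enoic acid | C/C=C(/C)C(=O)O | starting material
16 | (2Z)-2-methylbut-2-enoic 2,4,6-trichlorobenzoic anhydride (not isolated) | C/C=C(/C)C(=O)OC(=O)c1c(Cl)cc(Cl)cc1Cl | intermediate
17 | (2R,3R)-2-[3-(tert-butyldimethylsilyloxy)prop-1-en-2-yl]-5-(2-methyl-1,3-dioxolan-2-yl)-6-(triisopropylsilyloxy)-2,3-dihydro-1-benzofuran-3-yl (2Z)-2-methylbut-2-enoate | C=C(CO[Si](C)(C)C(C)(C)C)[C@H]1Oc2cc(O[Si](C(C)C)(C(C)C)C(C)C)c(C3(C)OCCO3)cc2[C@H]1OC(=O)/C(C)=C\C | intermediate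
18 | (2R,3R)-5-acetyl-2-[3-(tert-butyldimethylsilyloxy)prop-1-en-2-yl]-6-(triisopropylsilyloxy)-2,3-dihydro-1-benzofuran-3-yl (2Z)-2-methylbut-2-enoate | C=C(CO[Si](C)(C)C(C)(C)C)[C@H]1Oc2cc(O[Si](C(C)C)(C(C)C)C(C)C)c(C(C)=O)cc2[C@H]1OC(=O)/C(C)=C\C | intermediate
19 | (2R,3R)-5-acetyl-6-hydroxy-2-(3-hydroxyprop-1-en-2-yl)-2,3-dihydro-1-benzofuran-3-yl (2Z)-2-methylbut-2-enoate | C=C(CO)[C@H]1Oc2cc(O)c(C(C)=O)cc2[C@H]1OC(=O)/C(C)=C\C | intermediate
20 | (2R,3R)-2-[3-(acetyloxy)prop-1-en-2-yl]-5-acetyl-6-hydroxy-2,3-dihydro-1-benzofuran-3-yl (2Z)-2-methylbut-2-enoate | C=C(COC(C)=O)[C@H]1Oc2cc(O)c(C(C)=O)cc2[C@H]1OC(=O)/C(C)=C\C | target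

Total steps: 13. Longest linear sequence: 11 steps (4 to 20, steps 3 to 13).

Steps most likely to fail

1. Step 9 (transannular [2,3]-Wittig contraction). What may go wrong: lithiation at another site (aryl C10–H, vinylic C2–H, allylic C4–H), a competing [1,2]-shift or ring fragmentation, or loss of enantiocontrol because the lithiated carbon epimerises before it rearranges. Fallback, known reactions only, leaving the route at 8 and rejoining it at 17: the five-membered ring is closed by phenoxide opening of an enantioenriched epoxide. Phenol 8 is O-allylated (allyl bromide, K2CO3, acetone) to 2-(allyloxy)-5-(2-methyl-1,3-dioxolan-2-yl)-4-[(triisopropylsilyl)oxy]benzaldehyde F1. The alkenyllithium is made with t-BuLi (Et2O, −78 °C) from (E)-tert-butyl[(3-iodo-2-methylprop-2-en-1-yl)oxy]dimethylsilane F2, itself obtained from (E)-3-iodo-2-methylprop-2-en-1-ol with TBSCl and imidazole. Its addition to F1 gives racemic (2E)-1-[2-(allyloxy)-5-(2-methyl-1,3-dioxolan-2-yl)-4-[(triisopropylsilyl)oxy]phenyl]-4-[(tert-butyldimethylsilyl)oxy]-3-methylbut-2-en-1-ol F3. Sharpless kinetic resolution (Ti(OiPr)4, D-(−)-diisopropyl tartrate, t-BuOOH, 4 Å molecular sieves, CH2Cl2, −20 °C, stopped short of half conversion) should epoxidise the S alcohol to the erythro epoxy alcohol (R)-[2-(allyloxy)-5-(2-methyl-1,3-dioxolan-2-yl)-4-[(triisopropylsilyl)oxy]phenyl][(2R,3R)-3-{[(tert-butyldimethylsilyl)oxy]methyl}-3-methyloxiran-2-yl]methanol F4. Removal of the allyl group (Pd(PPh3)4, morpholine, THF, then 50 °C) frees the phenoxide, which opens the epoxide at the carbon next to the carbinol in the 5-exo mode with inversion. The erythro relationship thereby becomes 2,3-cis in (2S,3R)-2-[(2R)-1-[(tert-butyldimethylsilyl)oxy]-2-hydroxypropan-2-yl]-5-(2-methyl-1,3-dioxolan-2-yl)-6-[(triisopropylsilyl)oxy]-2,3-dihydro-1-benzofuran-3-ol F5. Its secondary hydroxyl is angeloylated as in step 10 to (2S,3R)-2-[(2R)-1-[(tert-butyldimethylsilyl)oxy]-2-hydroxypropan-2-yl]-5-(2-methyl-1,3-dioxolan-2-yl)-6-[(triisopropylsilyl)oxy]-2,3-dihydro-1-benzofuran-3-yl (2Z)-2-methylbut-2-enoate F6. Dehydration of the tertiary alcohol toward its methyl group (Burgess reagent, toluene, 50 °C) then gives 17.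

2. Step 8 (ring-closing metathesis). What may go wrong: the catalyst loads on the vinyl ether and rests as the aryloxy carbene, the hindered 1,1-disubstituted alkene engages too slowly, and intermolecular metathesis overtakes closure of the eight-membered ring. Fallback, leaving the route at 10 and rejoining it at 12: the ring is closed on an unhindered alkene and the C3 carbon is added afterwards. Alcohol 10 is allylated (NaH, allyl bromide, THF) to {2-(ethenyloxy)-5-[(prop-2-en-1-yloxy)methyl]-4-(2-methyl-1,3-dioxolan-2-yl)phenoxy}tri(propan-2-yl)silane F7. Ring-closing metathesis with the same catalyst, now initiated at the monosubstituted allyl terminus, gives 8-(2-methyl-1,3-dioxolan-2-yl)-9-[(triisopropylsilyl)oxy]-4H,6H-1,5-benzodioxocine F8. NBS at −78 °C followed by DBU brominates the enol ether by addition–elimination at C3, the only position from which the enol ether can re-form, to give 3-bromo-8-(2-methyl-1,3-dioxolan-2-yl)-9-[(triisopropylsilyl)oxy]-4H,6H-1,5-benzodioxocine F9. Stille coupling with (tributylstannyl)methanol (Pd(PPh3)4, dioxane, 90 °C) gives [8-(2-methyl-1,3-dioxolan-2-yl)-9-[(triisopropylsilyl)oxy]-4H,6H-1,5-benzodioxocin-3-yl]methanol F10. TBSCl and imidazole then give 12.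

3. Step 10 (angelate formation). What may go wrong: isomerisation of the Z acyl group to the E form during activation, sluggish acylation of the hindered cis alcohol, and heat- or base-induced loss of the benzylic oxygen with aromatisation to the benzofuran. Fallback, leaving the route at 14 and rejoining it at 17: the Z alkene is built on the ester. Alcohol 14 is acylated at room temperature with 2-[bis(2,2,2-trifluoroethoxy)phosphoryl]propanoic acid (DCC, DMAP, CH2Cl2) to give (2R,3R)-2-[3-(tert-butyldimethylsilyloxy)prop-1-en-2-yl]-5-(2-methyl-1,3-dioxolan-2-yl)-6-(triisopropylsilyloxy)-2,3-dihydro-1-benzofuran-3-yl 2-[bis(2,2,2-trifluoroethoxy)phosphoryl]propanoate F11. Still–Gennari olefination with acetaldehyde (KHMDS, 18-crown-6, THF, −78 °C) then gives the Z-configured ester 17.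

Further compounds
F1 | step 9 | 2-(allyloxy)-5-(2-methyl-1,3-dioxolan-2-yl)-4-[(triisopropylsilyl)oxy]benzaldehyde | O=Cc1cc(C2(C)OCCO2)c(O[Si](C(C)C)(C(C)C)C(C)C)cc1OCC=C
F2 | step 9 | (E)-tert-butyl[(3-iodo-2-methylprop-2-en-1-yl)oxy]dimethylsilane | I/C=C(\C)CO[Si](C)(C)C(C)(C)C
F3 | step 9 | racemic (2E)-1-[2-(allyloxy)-5-(2-methyl-1,3-dioxolan-2-yl)-4-[(triisopropylsilyl)oxy]phenyl]-4-[(tert-butyldimethylsilyl)oxy]-3-methylbut-2-en-1-ol | C=CCOc1cc(O[Si](C(C)C)(C(C)C)C(C)C)c(C2(C)OCCO2)cc1C(O)/C=C(\C)CO[Si](C)(C)C(C)(C)C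
F4 | step 9 | (R)-[2-(allyloxy)-5-(2-methyl-1,3-dioxolan-2-yl)-4-[(triisopropylsilyl)oxy]phenyl][(2R,3R)-3-{[(tert-butyldimethylsilyl)oxy]methyl}-3-methyloxiran-2-yl]methanol | C=CCOc1cc(O[Si](C(C)C)(C(C)C)C(C)C)c(C2(C)OCCO2)cc1[C@@H](O)[C@H]3O[C@]3(C)CO[Si](C)(C)C(C)(C)C
F5 | step 9 | (2S,3R)-2-[(2R)-1-[(tert-butyldimethylsilyl)oxy]-2-hydroxypropan-2-yl]-5-(2-methyl-1,3-dioxolan-2-yl)-6-[(triisopropylsilyl)oxy]-2,3-dihydro-1-benzofuran-3-ol | C[C@@](O)(CO[Si](C)(C)C(C)(C)C)[C@H]1Oc2cc(O[Si](C(C)C)(C(C)C)C(C)C)c(C3(C)OCCO3)cc2[C@H]1O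
F6 | step 9 | (2S,3R)-2-[(2R)-1-[(tert-butyldimethylsilyl)oxy]-2-hydroxypropan-2-yl]-5-(2-methyl-1,3-dioxolan-2-yl)-6-[(triisopropylsilyl)oxy]-2,3-dihydro-1-benzofuran-3-yl (2Z)-2-methylbut-2-enoate | C[C@@](O)(CO[Si](C)(C)C(C)(C)C)[C@H]1Oc2cc(O[Si](C(C)C)(C(C)C)C(C)C)c(C3(C)OCCO3)cc2[C@H]1OC(=O)/C(C)=C\C
F7 | step 8 | {2-(ethenyloxy)-5-[(prop-2-en-1-yloxy)methyl]-4-(2-methyl-1,3-dioxolan-2-yl)phenoxy}tri(propan-2-yl)silane | C=COc1cc(O[Si](C(C)C)(C(C)C)C(C)C)c(C2(C)OCCO2)cc1COCC=C
F8 | step 8 | 8-(2-methyl-1,3-dioxolan-2-yl)-9-[(triisopropylsilyl)oxy]-4H,6H-1,5-benzodioxocine | O1/C=C\COCc2cc(C3(C)OCCO3)c(O[Si](C(C)C)(C(C)C)C(C)C)cc12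
F9 | step 8 | 3-bromo-8-(2-methyl-1,3-dioxolan-2-yl)-9-[(triisopropylsilyl)oxy]-4H,6H-1,5-benzodioxocine | O1/C=C(Br)\COCc2cc(C3(C)OCCO3)c(O[Si](C(C)C)(C(C)C)C(C)C)cc12
F10 | step 8 | [8-(2-methyl-1,3-dioxolan-2-yl)-9-[(triisopropylsilyl)oxy]-4H,6H-1,5-benzodioxocin-3-yl]methanol | OC/C1=C/Oc2cc(O[Si](C(C)C)(C(C)C)C(C)C)c(C3(C)OCCO3)cc2COC1
F11 | step 10 | (2R,3R)-2-[3-(tert-butyldimethylsilyloxy)prop-1-en-2-yl]-5-(2-methyl-1,3-dioxolan-2-yl)-6-(triisopropylsilyloxy)-2,3-dihydro-1-benzofuran-3-yl 2-[bis(2,2,2-trifluoroethoxy)phosphoryl]propanoate | C=C(CO[Si](C)(C)C(C)(C)C)[C@H]1Oc2cc(O[Si](C(C)C)(C(C)C)C(C)C)c(C3(C)OCCO3)cc2[C@H]1OC(=O)C(C)P(=O)(OCC(F)(F)F)OCC(F)(F)F
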